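At 0.0855 min⁻¹ the starting complex falls in the south-east run between 2.00 min and 10.0 min. We assume that what the gas has put into solution stays steady from then on, so that each exchange runs pseudo-first-order on it.

| setting | south-east | flask |
|---|---|---|
| starting complex | 0.13 M | 0.13 M |
| leaving ligand | 0.065 M | 0.0650 M |
| gas | 52 mM (held) | 52 mM (held) |
| remark | the very flask that is asked about, followed so far |  |
| time |  | 50 min |

- south-east (time / min: starting complex / %, complex with one exchanged / %, complex with two exchanged / %): 2.00: 89.2, 11.0, 0.3; 4.00: 76.0, 23.6, 0.8; 6.00: 62.8, 34.5, 1.3; 8.00: 53.4, 43.8, 2.1; 10.0: 45.0, 50.6, 4.4

(scatter of a reading: 0.5 percentage points)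

* where most of what was charged as starting complex, at 50 min is found (complex with two exchanged / starting complex / complex with one exchanged)
* the largest share itself, whichever of these holds it, in percent of the starting complex charged

Both exchanges draw on that same supply, so we carry the second exchange's rate constant over the first's, the selectivity factor 0.177, read from complex with two exchanged at 10.0 min, one reading with a scatter of 0.5 percentage points. Time then drops out: the share of complex with one exchanged is the fraction of starting complex left, raised to that factor, minus that fraction, all over one minus the factor.

Running our rate on to 50 min leaves 1.47% of the starting complex, so we reckon 55.8% complex with one exchanged. The forecast says complex with one exchanged too, but at a higher 62%, noting that the “second step is slow”.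

    gas ⇌ incoming ligand, rate k1*(csat - [incoming ligand]) (kL = 0.00920 s⁻¹)
    starting complex + incoming ligand → leaving ligand + complex with one exchanged (k = 0.0700 M⁻¹ s⁻¹)
    complex with one exchanged + incoming ligand → leaving ligand + complex with two exchanged (k = 0.0120 M⁻¹ s⁻¹)
    2 incoming ligand → self-condensation product (k = 0.190 M⁻¹ s⁻¹)

The flask at 50 min holds 52.3% as complex with one exchanged, against 46.9% as complex with two exchanged. By then complex with one exchanged is made at 0.0955 of the rate at which it is used up. Incoming ligand in this flask did not stay steady, rising from 0.0200 M at 5.00 min to 0.0246 M at 50.0 min, and the 0.852% of starting complex left there is less than our 1.47%. Our factor, applied to that 0.852%, gives 51.2%. The same flask left until 12 min keeps 37.7% of its starting complex, for which the factor gives 56.4%, and that flask holds 56.6%.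

The readings were computed for an exercise.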